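The ratio of coupling to decomposition of the reagent in the reaction phase, a selectivity factor, contains no clock, and that is where this flask starts.

    reagent in the reaction phase → decomposed reagent (k1 = 0.00522 s⁻¹)
    starting material → decomposition product (k2 = 1.30 × 10⁻⁵ s⁻¹)
    reagent in the reaction phase ⇌ reagent in the second phase, rate k3*([reagent in the reaction phase] - [reagent in the second phase]/K3) per volume of the first phase (K3 = 2.63, k3 = 0.119 s⁻¹)
    starting material + reagent in the reaction phase → target (k4 = 4.94 M⁻¹ s⁻¹)
    reagent in the reaction phase ⇌ dormant form (K5 = 0.65, k5 = 0.0446 s⁻¹)

starting material 38 mM; reagent in the second phase 41.8 mM; time 1.5 min; volume of the second phase over the first 1.0

- in the second phase: reagent in the second phase; everything else is in the first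
- charges count per volume of the first phase; a concentration in a rate is the amount of a species over the volume of its own phase; every rate counts per litre of the first phase
- run time (flask): 1.5 min

- summer: doubling the transfer coefficient of step 3, all else as stated
- winter: doubling the amount of reagent in the second phase, all else as stated

1. target at 1.5 min, in percent of the starting material charged
2. the change that raises the amount of target at 1.5 min, in percent of the starting material charged most ("none" if none brings more than 2 percentage points) (summer / winter / none)
3. amount of target at 1.5 min, in percent of the starting material charged, after summer

Coupling consumes starting material at 4.94 M⁻¹ s⁻¹ times c(starting material) times c(reagent in the reaction phase), while decomposition makes decomposed reagent at 0.00522 s⁻¹ times c(reagent in the reaction phase). Dividing one rate by the other cancels the reagent and time, so c(decomposed reagent) equals a constant times the logarithm of charged over remaining starting material. That constant, 1.06 mM, is the loss concentration. Taking starting material down by a factor of 10 costs 2.44 mM of reagent, less than the 3.80 mM by which the reagent charge exceeds the starting material. So the quarrel at this blackboard is about the clock.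

The first chemist holds a delivery view. Counting the outward flow alone, reagent leaves the second phase with a half-life of 0.255 min, while coupling alone, at the starting material as charged, takes reagent in the reaction phase with a half-life of 0.062 min, which is shorter. In this view target follows delivery, which reaches 98.3% of the reagent charge by 1.5 min, and neither change has much to add.

The second chemist, and I with her, holds a pool view. Reagent also flows back, and the dormant form relaxes with a half-life of 0.102 min, much shorter than the run of 1.5 min, so she counts the second phase, the reaction phase and the dormant form as one pool with a free share, at balance, of 23.4%. Coupling is then second order in two falling amounts. Taking the two charges as equal, my reckoning gives 79.8%, and it points to winter.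

The forecast stands lower than my figure but chooses as the pool view does: 75%, winter, and 76.5% after summer, and of the chosen change it says “doubling the reagent charge removes the real limit”.

The simulation gives 76.1% and winter, which adds 22 percentage points, while summer adds 3.6 points and reaches 79.7%. In this flask 18.1% of the reagent charge still stands in the second phase, and the loss concentration with 24% of starting material left gives 1.51 mM against the simulation's 1.51 mM of decomposed reagent. The delivery view holds up in the neighbour flask with 150 mM of starting material. Its 73% of starting material remaining gives 0.327 mM against the simulation's 0.326 mM of decomposed reagent, its target is 39.8 mM from a reagent charge of 41.8 mM, and its second phase holds 3.50% of that charge.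

The constants used here are invented; what happens was integrated by code.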